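**Remark:** locants follow germacranolide numbering in every intermediate, the bicyclic ones included (ring C1–C10, lactone carbons C11–C13, C14 on C10, C15 on C4); 6 and 17 are taken as purchased reagents.

## Analysis of the target

Target 34 is a germacranolide: a ten-membered carbocycle (C1–C10) carrying a fused α-(hydroxymethyl)butenolide (O6–C12(=O)–C11=C7, C13–OH) and a 4,5-epoxide. It has five stereocentres: C4 (R), C5 (R), C6 (S), C8 (S) and C10 (R). C4 and C5 are the ends of a trans epoxide, which is the oxidation product of an E C4=C5 olefin, with the epoxide oxygen anti to C7 across C5–C6. O6, O8 and O10 are all syn when C5–C10 is drawn as a zigzag, and the quaternary C10 is separated from the others by C9. The sensitive groups are the epoxide next to the lactone oxygen, the tertiary α-acetoxy ketone, two acetates that can migrate to the free C13 hydroxyl, and the acidic H6 of the butenolide. The hard parts are forming a ten-membered ring with a defined olefin geometry, relaying configuration between C10 and the C6/C8 pair across a flexible ring, and telling the two one-carbon groups on C11 apart. The strategy rests on one relation: the methyl-bearing C4 and the oxygenated C8 are linked by C5–C6–C7, so an extra C4–C8 bond makes these five atoms the ring of 2-methylcyclopentane-1,3-dione (1), fused to a seven-membered ring (C9, C10, C1, C2, C3). Breaking that bond with a leaving group on C5 and an oxyanion on C8 returns the C8 carbonyl and the C4=C5 olefin.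

## Retrosynthetic reasoning

**34 ⇒ 33.** The epoxide is removed first. It would not survive the acidic and fluoride steps of the endgame, and the E olefin of 33 is the direct product of the ring-forming step. The forward step must oxidise only the electron-rich C4=C5 olefin, on its outer face.

**33 ⇒ 32 ⇒ 31 ⇒ 30 ⇒ 29.** O13 is masked as a silyl ether, the C10 acetate is removed, and the C1 carbonyl is taken back to a C1,C10-diol held as an acetonide. The C1 ketone is 1,4 to the C8 carbonyl. With both present, an enolate at C7 would close a five-membered ring across the macrocycle, and the C2 hydrogens would compete with those at C7. A silyl ether on O10 would sit 1,3 to the C8 alkoxide of the key step and could migrate to it. One acetonide over O1 and O10 avoids all three problems.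

**29 ⇒ 27 ⇒ 26.** The lactone C–O bond is cut and C6 is taken back through its ketone to a methylene. In 26, C6 is the only doubly allylic carbon (between C4=C5 and C7=C11), so it can be oxidised selectively; reduction then sets C6 and the cis ester closes the ring. O8 must already be acetylated so that it cannot compete for the ester.

**26 ⇒ 25 ⇒ 24 ⇒ 22 ⇒ 16 + 20.** The C7–C11 bond is cut by a retro-aldol condensation between the C7 enolate of ketone 16 and keto ester 20. Keto ester 20 brings C11, C12 at the acid level and C13 with its oxygen protected, so the two arms on C11 never need to be told apart later. The price is that the geometry of the tetrasubstituted olefin must be controlled. Keto ester 20 comes from acrylate 17 in two steps.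

**16 ⇒ 14 (key disconnection).** The C4–C8 bond is re-formed, which turns the ten-membered ketone into the bicyclo[5.3.0]decane 14 with a free tertiary C8 hydroxyl and a C5 mesylate. Forward, a Grob fragmentation uncovers the ring instead of closing it, and the olefin geometry follows from the relative configuration at C4/C5. After fragmentation C10 is the only stereocentre that matters.

**14 ⇒ 13 ⇒ 12 ⇒ 10.** The mesylate and acetonide are removed, and O1 and O10 are traced to a syn dihydroxylation of a C10=C1 olefin. The tertiary C8 hydroxyl directs it, which relays the configuration of C8 to C10.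

**10 ⇒ 9 ⇒ 8.** The C5 carbinol must be cis to the C4 methyl for an E olefin. A hydroxyl-directed reduction of ketone 9 gives this if the C8 hydroxyl is trans to the methyl. This is why the bicycle is trans-fused: in a cis-fused isomer both steric approach and hydroxyl delivery would put O5 trans to the methyl, leading to the Z olefin.

**8 ⇒ 7.** The seven-membered ring is opened at C10=C1 by a retro ring-closing metathesis. A trans fusion is what two arms on opposite faces of the cyclopentane give.

**7 ⇒ 5 + 6.** The C8–C9 bond is cut: methallyl reagent 6 adds to the ketone of 5 anti to the chain, which places the C8 hydroxyl trans to the methyl.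

**5 ⇒ 4 ⇒ 3 ⇒ 1 + 2.** Diol precursor 5 comes from the prochiral dione 4 by a catalyst-controlled mono-reduction. This is the single step that sets the absolute configuration (at C4); the carbinol it creates is only a marker and is later oxidised and re-reduced. Dione 4 comes from 1 and acrolein (2) by Michael addition and methylenation.

## Alternatives that were turned down

**Alternative 1:** The cut runs through C6–C7, C11–C12 and O6–C12 at once, so that carbocycle and butenolide open together to the acyclic epoxy ynal A1. A1 already carries the C8 and C10 acetates, a C1 silyl ether, the epoxide and a PMB ether on O13. Forward, Mo(CO)6 with dimethyl sulfoxide would join the C6 aldehyde, the C7–C11 alkyne and carbon monoxide in a hetero-Pauson–Khand reaction to give A2.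
- For: three bonds and two rings form in one step. The butenolide arrives with C12 and C13 already differentiated and with no olefin-geometry question. All centres but C6 are made on an open chain. A2 is only a few operations from 34. On convergence and on step count after ring formation this is stronger than the chosen route.
- Against: the reaction is dependable when the tether closes a five- or six-membered carbocycle. Here eight atoms separate C6 and C7, so the metallacycle must form across a ten-membered ring with nothing to fold the chain, and oligomerisation is the likely course. The aldehyde is α to an epoxide and the alkyne is propargylic to an acetate, both exposed to a Lewis-acidic metal with heating. C6 is created with only the neighbouring epoxide to bias it.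
- Comparison: the chosen route gives up convergence and has a longer endgame, but it obtains the ring by cutting a bond in a rigid bicycle, where ring size carries no penalty, and it fixes the olefin geometry by a stereoelectronic rule.

**Alternative 2:** The bonds cut are O6–C6 and O–C5, both on an intact ten-membered ring. The precursor is the dienoic acid A3 with a 5E olefin, the tertiary C4 hydroxyl and a chloroacetate on O13. Forward, electrophilic iodine made at the anode adds to C5=C6, the C12 carboxylate opens the iodonium ion at C6, and the C4 hydroxyl displaces the oxidatively activated C5 iodide to give A4, the chloroacetate of the target.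
- For: C5 and C6 are set by a stereospecific sequence (anti addition, then inversion) that places the two oxygens exactly as in 34. The epoxide sees only a mild deprotection afterwards. For the C4/C5/C6 relationship this is more reliable than a face-selective epoxidation, so on this point it is stronger than the chosen endgame.
- Against: all the difficulty moves into A3. A ten-membered ring with a conjugated diene acid, a tertiary allylic alcohol and the α-acetoxy ketone must exist first, and this plan does not say how the ring or the 5E olefin arise. The C4 hydroxyl can open the iodonium ion directly, the carboxylate can attack C5, and the face of iodonium formation depends on the conformation of a flexible ring.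
- Comparison: as an endgame it is shorter, but it is not a plan for the ring. The chosen route solves ring and olefin geometry in one step and accepts a plainer finish.

**Alternative 3:** The ring is cut at C9–C10, giving the acyclic bromo diketone A5. A5 has an α-bromo ketone at C8/C9 and a C10 methyl ketone next to a C1 PMB ether, with the epoxide, a C6 silyl ether and a silylene-protected diol on C11. Forward, SmI2 reduces the C9 bromide to the samarium enolate of the C8 ketone, which adds to the chelated C10 ketone and forms C9–C10, the C10 carbinol and the ring in A6.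
- For: the enolate forms regiospecifically without base, both partners are held on the metal, and the ring-closing step also creates C10. In bond and stereocentre economy of the key step this is stronger than a fragmentation that creates neither.
- Against: A5 is a long, fully functionalised chain that carries the epoxide through every step. The C8 ketone is an enone, so electron transfer to it and loss of the allylic C6 oxygen compete with reduction of the bromide. The relay from C1 to C10 across a forming ten-membered ring is hard to predict. After A6 the late problems remain: syn reduction at C8, telling C12 from C13, oxidation at C1 and acetylation.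
- Comparison: both make the ring in one step. The alternative gains a stereocentre there but needs a long linear precursor, whereas the chosen route reaches its precursor in ten steps from a simple dione and keeps the epoxide for the last step.

Key step: step 11

## Route

Step 1
Reactants: 1 2-methylcyclopentane-1,3-dione; 2 acrolein
Product: 3 3-(1-methyl-2,5-dioxocyclopentyl)propanal
Conditions: H2O, rt
Reagents that add atoms: none
Why: Michael addition of the enolised 1,3-dione to acrolein; C-alkylation at the doubly activated carbon gives the quaternary, still prochiral C4 and the chain C3–C2–C1.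

Step 2
Reactants: 3 3-(1-methyl-2,5-dioxocyclopentyl)propanal
Product: 4 2-(but-3-en-1-yl)-2-methylcyclopentane-1,3-dione
Conditions: Ph3PCH3Br, KN(SiMe3)2, THF, 0 °C; then 3, −78 → 0 °C
Reagents that add atoms: methyltriphenylphosphonium bromide, C[P+](c1ccccc1)(c1ccccc1)c1ccccc1.[Br-]
Why: Wittig methylenation; the unstabilised ylide takes the aldehyde much faster than the two hindered ring ketones, and the new terminal carbon is only a handle for metathesis.

Step 3
Reactants: 4 2-(but-3-en-1-yl)-2-methylcyclopentane-1,3-dione
Product: 5 (2S,3S)-2-(but-3-en-1-yl)-3-hydroxy-2-methylcyclopentan-1-one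
Conditions: (R)-2-methyl-CBS-oxazaborolidine (20 mol %), catecholborane, toluene, −78 °C
Reagents that add atoms: none
Why: Corey–Bakshi–Shibata reduction that desymmetrises the dione: the catalyst fixes the (S) carbinol and hydride enters anti to the butenyl chain, so one enantiotopic carbonyl reacts and C4 becomes (S); the minor diastereomer, which would carry the opposite C4, is removed by chromatography.

Step 4
Reactants: 5 (2S,3S)-2-(but-3-en-1-yl)-3-hydroxy-2-methylcyclopentan-1-one; 6 2-methylallylmagnesium chloride
Product: 7 (1S,2S,3S)-2-(but-3-en-1-yl)-2-methyl-1-(2-methylallyl)cyclopentane-1,3-diol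
Conditions: CH2=C(CH3)CH2MgCl (3 equiv), THF, −78 °C
Reagents that add atoms: none
Why: Grignard 1,2-addition; allylic magnesium reagents add under steric control, and the butenyl chain and the C5 oxygen on one face send the methallyl group to the methyl face, so the tertiary C8 hydroxyl is trans to the C4 methyl.

Step 5
Reactants: 7 (1S,2S,3S)-2-(but-3-en-1-yl)-2-methyl-1-(2-methylallyl)cyclopentane-1,3-diol
Product: 8 (4S,5S,8S)-4,10-dimethylbicyclo[5.3.0]dec-1(10)-ene-5,8-diol (trans-fused; 5-OH and 8-OH cis to each other and trans to the C4 methyl)
Conditions: second-generation Grubbs catalyst (5 mol %), CH2Cl2 (5 mM), 40 °C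
Reagents that add atoms: none
Why: ring-closing olefin metathesis of a terminal and a 1,1-disubstituted olefin closes the seven-membered ring as the trisubstituted C10=C1 olefin; the fusion is trans because the two arms lie on opposite faces of the cyclopentane.

Step 6
Reactants: 8 (4S,5S,8S)-4,10-dimethylbicyclo[5.3.0]dec-1(10)-ene-5,8-diol
Product: 9 (4R,8S)-8-hydroxy-4,10-dimethylbicyclo[5.3.0]dec-1(10)-en-5-one
Conditions: Dess–Martin periodinane, CH2Cl2, rt
Reagents that add atoms: none
Why: Dess–Martin oxidation of the only secondary alcohol; the tertiary hydroxyl and the olefin are inert, and the non-basic medium avoids retro-aldol cleavage of the β-hydroxy ketone.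

Step 7
Reactants: 9 (4R,8S)-8-hydroxy-4,10-dimethylbicyclo[5.3.0]dec-1(10)-en-5-one
Product: 10 (4S,5R,8S)-4,10-dimethylbicyclo[5.3.0]dec-1(10)-ene-5,8-diol (5-OH cis to the C4 methyl and anti to 8-OH)
Conditions: Me4NBH(OAc)3, MeCN/AcOH, −20 °C
Reagents that add atoms: none
Why: Evans–Saksena reduction; the C8 hydroxyl binds boron and delivers hydride to its own face of C5, so the new hydroxyl is anti to O8 and therefore cis to the C4 methyl, and attack anti to the angular methyl points the same way.

Step 8
Reactants: 10 (4S,5R,8S)-4,10-dimethylbicyclo[5.3.0]dec-1(10)-ene-5,8-diol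
Product: 12 (1S,4S,5R,8S,10R)-4,10-dimethylbicyclo[5.3.0]decane-1,5,8,10-tetraol (1-OH/8-OH/10-OH on one face; 5-OH and the C4 methyl on the other), via osmate ester–TMEDA chelate 11 (not isolated)
Conditions: OsO4, TMEDA, CH2Cl2, −78 °C; then aq. Na2SO3, rt
Reagents that add atoms: osmium tetroxide, O=[Os](=O)(=O)=O
Why: hydrogen-bond-directed syn dihydroxylation; the OsO4·TMEDA complex accepts a hydrogen bond from the homoallylic C8 hydroxyl and adds to that face of the C10=C1 olefin, giving the cis-diol with O10 cis to O8 and C10 (R).

Step 9
Reactants: 12 (1S,4S,5R,8S,10R)-4,10-dimethylbicyclo[5.3.0]decane-1,5,8,10-tetraol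
Product: 13 1,10-O-isopropylidene derivative of 12 (5-OH and 8-OH free)
Conditions: 2,2-dimethoxypropane, PPTS (cat.), acetone, rt
Reagents that add atoms: 2,2-dimethoxypropane, COC(C)(C)OC
Why: acetal exchange; only the cis-1,2-diol can form a five-membered acetonide, since the C5 and C8 hydroxyls are trans across the cyclopentane.

Step 10
Reactants: 13 1,10-O-isopropylidene derivative of 12
Product: 14 5-O-methanesulfonate of 13 (mesylate cis to the C4 methyl; 8-OH free; trans-fused)
Conditions: MsCl, pyridine, DMAP (cat.), CH2Cl2, 0 °C
Reagents that add atoms: methanesulfonyl chloride, CS(=O)(=O)Cl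
Why: sulfonylation without sulfene formation takes the secondary C5 hydroxyl and leaves the tertiary C8 hydroxyl, which must stay free for the fragmentation.

Step 11
Reactants: 14 5-O-methanesulfonate of 13
Product: 16 (1S,10R,4E)-1,10-(isopropylidenedioxy)-4,10-dimethylcyclodec-4-en-8-one, via potassium C8-alkoxide 15 (not isolated)
Conditions: KN(SiMe3)2 (1.05 equiv), THF, 0 °C → rt; pH 7 buffer
Reagents that add atoms: none
Why: KN(SiMe3)2 deprotonates the tertiary C8 hydroxyl to alkoxide 15, whose oxygen lone pair pushes into the C4–C8 bond while the electrons of that bond expel the C5 mesylate in one concerted step, giving the C8 ketone and the C4=C5 olefin. This is a Grob fragmentation of a cyclic 1,3-diol monosulfonate, the reaction type that opens fused bicycles to (E)-cycloalkenones. The ten-membered ring is not closed end to end but uncovered by scission of the bond shared by the five- and seven-membered rings, so no entropic or transannular cost is paid in a bond-forming step. No stereocentre is created: C4, C5 and C8 disappear, and C1 and C10 are untouched. The selectivity needed is the E geometry, and it is secured because the C5–O bond, cis to the angular methyl in the trans-fused bicycle, is pseudo-equatorial and antiperiplanar to C4–C8, which places C3 and C6 anti in the reacting conformer. Displacement at C5 by O8 would need a bridged oxetane and is not possible. One equivalent of base is used because the product is a β-alkoxy ketone that excess base would enolise and open at the dioxolane.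

Step 12
Reactants: 17 ethyl 2-(hydroxymethyl)acrylate
Product: 18 ethyl 2-{[(tert-butyldiphenylsilyl)oxy]methyl}acrylate
Conditions: TBDPSCl, imidazole, CH2Cl2, rt
Reagents that add atoms: tert-butyl(chloro)diphenylsilane, CC(C)(C)[Si](Cl)(c1ccccc1)c1ccccc1
Why: silylation of the primary alcohol; the bulky, acid-stable silyl ether carries O13 to the penultimate step.

Step 13
Reactants: 18 ethyl 2-{[(tert-butyldiphenylsilyl)oxy]methyl}acrylate
Product: 20 ethyl 3-[(tert-butyldiphenylsilyl)oxy]-2-oxopropanoate, via ozonide 19 (not isolated)
Conditions: O3, CH2Cl2, −78 °C; then Me2S, −78 °C → rt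
Reagents that add atoms: ozone, [O-][O+]=O
Why: ozonolysis of the 1,1-disubstituted olefin and reduction of the ozonide give the α-keto ester, a C11–C13 unit with C12 at the acid level and O13 protected.

Step 14
Reactants: 16 (1S,10R,4E)-1,10-(isopropylidenedioxy)-4,10-dimethylcyclodec-4-en-8-one; 20 ethyl 3-[(tert-butyldiphenylsilyl)oxy]-2-oxopropanoate
Product: 22 aldol adduct: 16 bearing at C7 the group C(OH)(CO2Et)(CH2OSiPh2t-Bu) (C7 and C11 epimers), via lithium C7(8)-enolate 21 (not isolated)
Conditions: LiN(i-Pr)2, THF, −78 °C; then 20, −78 °C; AcOH quench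
Reagents that add atoms: none
Why: kinetic aldol addition; deprotonation should occur at C7 and not at the neopentyl-type C9, the acetal oxygen is too poor a leaving group to be expelled at −78 °C, and the highly electrophilic keto group of 20 is attacked faster than its α-hydrogens are removed.

Step 15
Reactants: 22 aldol adduct
Product: 24 enone ester: C8 ketone with C7=C11 olefin (CO2Et cis to C6; CH2OSiPh2t-Bu cis to C8), via tertiary C11 mesylate 23 (not isolated)
Conditions: MsCl, Et3N, DMAP (cat.), CH2Cl2, 0 °C → rt
Reagents that add atoms: none
Why: dehydration by sulfonylation of the tertiary alcohol (through sulfene) and E1cB elimination via the C7 enolate; in the elimination the ester should avoid the enolate oxygen and the bulky silyloxymethyl group should avoid the C6 methylene, so the isomer with the ester cis to C6 is expected to prevail and is separated from the other.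

Step 16
Reactants: 24 enone ester
Product: 25 (8S)-allylic alcohol of 24
Conditions: (R)-2-methyl-CBS-oxazaborolidine, catecholborane, toluene, −78 °C
Reagents that add atoms: none
Why: Corey–Bakshi–Shibata reduction of the enone under reagent control, with the alkenyl branch as the large group, gives the (8S) alcohol with O8 syn to O10; the tetrasubstituted olefin disfavours conjugate reduction, and any geometric isomer carried along lactonises onto O8 and is removed here.

Step 17
Reactants: 25 (8S)-allylic alcohol
Product: 26 (8S)-acetate of 25
Conditions: Ac2O, pyridine, DMAP (cat.), CH2Cl2, rt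
Reagents that add atoms: acetic anhydride, CC(=O)OC(C)=O
Why: acylation installs the C8 acetate of the target and blocks O8 against lactonisation and oxidation.

Step 18
Reactants: 26 (8S)-acetate
Product: 27 6-ketone of 26 (cross-conjugated dienone)
Conditions: CrO3, 3,5-dimethylpyrazole, CH2Cl2, −20 °C
Reagents that add atoms: chromium trioxide, O=[Cr](=O)=O
Why: allylic oxidation with the CrO3–3,5-dimethylpyrazole complex; C6 is the only doubly allylic methylene and the only carbon of the resulting pentadienyl system that can end as a ketone, since the termini C4 and C11 are fully substituted.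

Step 19
Reactants: 27 6-ketone
Product: 29 (1S,6R,8S,10R)-8-acetoxy-13-[(tert-butyldiphenylsilyl)oxy]-1,10-(isopropylidenedioxy)germacra-4E,7(11)-dien-12,6-olide, via (6R)-hydroxy ester 28 (not isolated)
Conditions: (S)-2-methyl-CBS-oxazaborolidine, catecholborane, toluene, −78 °C; then PPTS (cat.), CH2Cl2, rt
Reagents that add atoms: none
Why: Corey–Bakshi–Shibata reduction of the dienone, with the α-branched C7 alkenyl as the large group, sets C6 with O6 syn to O8, and the γ-hydroxy ester with its ester cis to C6 closes to the butenolide under mild acid catalysis.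

Step 20
Reactants: 29 butenolide acetonide
Product: 30 1,10-diol of 29
Conditions: AcOH/H2O (4:1), 40 °C
Reagents that add atoms: none
Why: mild acetal hydrolysis; the acetate, lactone and silyl ether tolerate aqueous acetic acid, and the trisubstituted olefin is not protonated under these conditions.

Step 21
Reactants: 30 1,10-diol
Product: 31 10-hydroxy-1-ketone
Conditions: Dess–Martin periodinane, CH2Cl2, 0 °C → rt
Reagents that add atoms: none
Why: Dess–Martin oxidation of the secondary C1 hydroxyl; the tertiary C10 hydroxyl cannot be oxidised and no other hydroxyl is free.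

Step 22
Reactants: 31 10-hydroxy-1-ketone
Product: 32 8,10-diacetate
Conditions: Ac2O, DMAP, Et3N, CH2Cl2, 35 °C
Reagents that add atoms: acetic anhydride, CC(=O)OC(C)=O
Why: DMAP-catalysed acylation of the tertiary α-ketol; it needs forcing, but the amine bases are too weak to remove H6 of the butenolide.

Step 23
Reactants: 32 8,10-diacetate
Product: 33 (6R,8S,10R)-8,10-diacetoxy-13-hydroxy-1-oxogermacra-4E,7(11)-dien-12,6-olide
Conditions: HF·pyridine, pyridine, THF, 0 °C → rt
Reagents that add atoms: none
Why: fluoride cleavage of the silyl ether in a buffered, slightly acidic medium, which keeps both acetates in place and prevents acyl migration to O13.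

Step 24
Reactants: 33 13-alcohol
Product: 34 (4R,5R,6S,8S,10R)-8,10-diacetoxy-4,5-epoxy-13-hydroxy-1-oxogermacr-7(11)-en-12,6-olide (target)
Conditions: dimethyldioxirane, acetone, −20 °C
Reagents that add atoms: dimethyldioxirane, CC1(C)OO1
Why: epoxidation by a neutral electrophilic oxidant; only the electron-rich trisubstituted olefin reacts (the butenolide olefin is electron-poor and the dioxirane does not effect Baeyer–Villiger oxidation), and attack on the outer face of the E olefin, anti to C7 with H5 and H6 anti, should give the (4R,5R) epoxide as in related 12,6-olides.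

## Compound list

1 | 2-methylcyclopentane-1,3-dione | CC1C(=O)CCC1=O | starting material
2 | acrolein | C=CC=O | starting material
3 | 3-(1-methyl-2,5-dioxocyclopentyl)propanal | CC1(CCC=O)C(=O)CCC1=O | intermediate
4 | 2-(but-3-en-1-yl)-2-methylcyclopentane-1,3-dione | CC1(CCC=C)C(=O)CCC1=O | intermediate
5 | (2S,3S)-2-(but-3-en-1-yl)-3-hydroxy-2-methylcyclopentan-1-one (hydroxyl cis to the butenyl chain) | O=C1CC[C@H](O)[C@]1(C)CCC=C | intermediate
6 | 2-methylallylmagnesium chloride | CC(=C)C[Mg]Cl | starting material
7 | (1S,2S,3S)-2-(but-3-en-1-yl)-2-methyl-1-(2-methylallyl)cyclopentane-1,3-diol | O[C@@]1(CC(C)=C)[C@@](C)(CCC=C)[C@@H](O)CC1 | intermediate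
8 | (4S,5S,8S)-4,10-dimethylbicyclo[5.3.0]dec-1(10)-ene-5,8-diol, trans-fused, hydroxyls cis to each other | O[C@@]12CC(C)=CCC[C@@]1(C)[C@@H](O)CC2 | intermediate
9 | (4R,8S)-8-hydroxy-4,10-dimethylbicyclo[5.3.0]dec-1(10)-en-5-one, trans-fused | O[C@@]12CC(C)=CCC[C@@]1(C)C(=O)CC2 | intermediate
10 | (4S,5R,8S)-4,10-dimethylbicyclo[5.3.0]dec-1(10)-ene-5,8-diol, trans-fused, 5-OH cis to the C4 methyl | O[C@@]12CC(C)=CCC[C@@]1(C)[C@H](O)CC2 | intermediate
11 | osmate ester–TMEDA chelate of 10 (O1 and O10 on osmium) | O[C@@]12C[C@@]3(C)O[Os-2]4(=O)(=O)(O[C@H]3CC[C@@]1(C)[C@H](O)CC2)[N+](C)(C)CC[N+]4(C)C | intermediate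
12 | (1S,4S,5R,8S,10R)-4,10-dimethylbicyclo[5.3.0]decane-1,5,8,10-tetraol | O[C@@]12C[C@@](C)(O)[C@@H](O)CC[C@@]1(C)[C@H](O)CC2 | intermediate
13 | 1,10-O-isopropylidene derivative of 12 | O[C@@]12C[C@@]3(C)OC(C)(C)O[C@H]3CC[C@@]1(C)[C@H](O)CC2 | intermediate
14 | 5-O-methanesulfonate of 13 (fragmentation precursor) | O[C@@]12C[C@@]3(C)OC(C)(C)O[C@H]3CC[C@@]1(C)[C@H](OS(C)(=O)=O)CC2 | intermediate
15 | potassium C8-alkoxide of 14 | [K+].[O-][C@@]12C[C@@]3(C)OC(C)(C)O[C@H]3CC[C@@]1(C)[C@H](OS(C)(=O)=O)CC2 | intermediate
16 | (1S,10R,4E)-1,10-(isopropylidenedioxy)-4,10-dimethylcyclodec-4-en-8-one | O=C1C[C@@]2(C)OC(C)(C)O[C@H]2CC/C(C)=C/CC1 | intermediate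
17 | ethyl 2-(hydroxymethyl)acrylate | C=C(CO)C(=O)OCC | starting material
18 | ethyl 2-{[(tert-butyldiphenylsilyl)oxy]methyl}acrylate | C=C(CO[Si](c1ccccc1)(c1ccccc1)C(C)(C)C)C(=O)OCC | intermediate
19 | ozonide (1,2,4-trioxolane) of 18 | CCOC(=O)C1(CO[Si](c2ccccc2)(c2ccccc2)C(C)(C)C)OCOO1 | intermediate
20 | ethyl 3-[(tert-butyldiphenylsilyl)oxy]-2-oxopropanoate | CCOC(=O)C(=O)CO[Si](c1ccccc1)(c1ccccc1)C(C)(C)C | intermediate
21 | lithium C7(8)-enolate of 16 | [Li+].[O-]C=1C[C@@]2(C)OC(C)(C)O[C@H]2CC/C(C)=C/CC=1 | intermediate
22 | aldol adduct of 16 and 20 (C7 and C11 epimers) | O=C1C[C@@]2(C)OC(C)(C)O[C@H]2CC/C(C)=C/CC1C(O)(CO[Si](c3ccccc3)(c3ccccc3)C(C)(C)C)C(=O)OCC | intermediate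
23 | C11 methanesulfonate of 22 | O=C1C[C@@]2(C)OC(C)(C)O[C@H]2CC/C(C)=C/CC1C(OS(C)(=O)=O)(CO[Si](c3ccccc3)(c3ccccc3)C(C)(C)C)C(=O)OCC | intermediate
24 | enone ester (C7=C11; ester cis to C6) | O=C1C[C@@]2(C)OC(C)(C)O[C@H]2CC/C(C)=C/C/C1=C(/CO[Si](c3ccccc3)(c3ccccc3)C(C)(C)C)C(=O)OCC | intermediate
25 | (8S)-allylic alcohol | O[C@H]1C[C@@]2(C)OC(C)(C)O[C@H]2CC/C(C)=C/C/C1=C(/CO[Si](c3ccccc3)(c3ccccc3)C(C)(C)C)C(=O)OCC | intermediate
26 | (8S)-acetate | CC(=O)O[C@H]1C[C@@]2(C)OC(C)(C)O[C@H]2CC/C(C)=C/C/C1=C(/CO[Si](c3ccccc3)(c3ccccc3)C(C)(C)C)C(=O)OCC | intermediate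
27 | 6-ketone (cross-conjugated dienone) | CC(=O)O[C@H]1C[C@@]2(C)OC(C)(C)O[C@H]2CC/C(C)=C/C(=O)/C1=C(/CO[Si](c3ccccc3)(c3ccccc3)C(C)(C)C)C(=O)OCC | intermediate
28 | (6R)-hydroxy ester | CC(=O)O[C@H]1C[C@@]2(C)OC(C)(C)O[C@H]2CC/C(C)=C/[C@@H](O)/C1=C(/CO[Si](c3ccccc3)(c3ccccc3)C(C)(C)C)C(=O)OCC | intermediate
29 | (1S,6R,8S,10R)-8-acetoxy-13-silyloxy-1,10-(isopropylidenedioxy)germacra-4E,7(11)-dien-12,6-olide | CC(=O)O[C@H]1C[C@@]2(C)OC(C)(C)O[C@H]2CC/C(C)=C/[C@H]2OC(=O)C(CO[Si](c3ccccc3)(c3ccccc3)C(C)(C)C)=C12 | intermediate
30 | 1,10-diol of 29 | CC(=O)O[C@H]1C[C@@](C)(O)[C@@H](O)CC/C(C)=C/[C@H]2OC(=O)C(CO[Si](c3ccccc3)(c3ccccc3)C(C)(C)C)=C12 | intermediate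
31 | 10-hydroxy-1-ketone | CC(=O)O[C@H]1C[C@@](C)(O)C(=O)CC/C(C)=C/[C@H]2OC(=O)C(CO[Si](c3ccccc3)(c3ccccc3)C(C)(C)C)=C12 | intermediate
32 | 8,10-diacetate | CC(=O)O[C@H]1C[C@@](C)(OC(C)=O)C(=O)CC/C(C)=C/[C@H]2OC(=O)C(CO[Si](c3ccccc3)(c3ccccc3)C(C)(C)C)=C12 | intermediate
33 | (6R,8S,10R)-8,10-diacetoxy-13-hydroxy-1-oxogermacra-4E,7(11)-dien-12,6-olide | CC(=O)O[C@H]1C[C@@](C)(OC(C)=O)C(=O)CC/C(C)=C/[C@H]2OC(=O)C(CO)=C12 | intermediate
34 | (4R,5R,6S,8S,10R)-8,10-diacetoxy-4,5-epoxy-13-hydroxy-1-oxogermacr-7(11)-en-12,6-olide | CC(=O)O[C@H]1C[C@@](C)(OC(C)=O)C(=O)CC[C@@]2(C)O[C@@H]2[C@H]2OC(=O)C(CO)=C12 | target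

## Step count and least certain steps

Total: 24 steps. Longest linear sequence: 22 steps (steps 1–11 and 14–24); steps 12–13 prepare keto ester 20.

**Step 11 (key step).** Most likely failure: after fragmentation the β-alkoxy ketone is enolised toward C9 by remaining base or by alkoxide 15, and the dioxolane is opened by β-elimination. If alignment is poorer than assumed, anti-elimination of the mesylate toward C6 would also compete. Fallback (fragmentation under reducing conditions): 14 is treated with KOt-Bu in t-BuOH/THF in the presence of NaBH4, so that the ketone is reduced as it forms to the (E)-cyclodecenol F1 (C8 epimers). F1 is then oxidised with Dess–Martin periodinane back to 16.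

**Step 15.** Most likely failure: poor control of the geometry of the tetrasubstituted C7=C11 olefin, because the E1cB step has only a modest stereochemical bias. The isomer with the ester cis to C8 is lost, since it lactonises onto O8 in step 16.

**Step 18.** Most likely failure: oxygen transfer at the wrong position (C3, or a terminus of the pentadienyl system) and over-oxidation. Fallback (ionic closure instead of C–H oxidation): from 26, radical bromination (N-bromosuccinimide, light) gives the allylic bromide F2; its allylic isomer would converge. AgOTf in wet nitromethane ionises it, and the cis ester oxygen captures the allyl cation at C6 in a five-membered ring, giving 29. The C6 configuration is then under substrate control, and an epimer would have to be separated.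

**Step 16.** Most likely failure: poor facial selectivity, because the catalyst has to tell the tetrasubstituted alkenyl carbon C7 from the neopentyl-type C9. Fallback (substrate control, then inversion): 24 is reduced with NaBH4/CeCl3. If the (8R) alcohol F3 is the main product, a Mitsunobu reaction with acetic acid (PPh3, diisopropyl azodicarboxylate) inverts C8 and gives acetate 26 directly.

**Step 24.** Most likely failure: poor facial selectivity, if the ring with the C1 ketone populates a second orientation of the olefin.

## Further compounds

F1 | step 11 | (1S,10R,4E)-1,10-(isopropylidenedioxy)-4,10-dimethylcyclodec-4-en-8-ol (C8 epimers) | OC1C[C@@]2(C)OC(C)(C)O[C@H]2CC/C(C)=C/CC1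
F2 | step 18 | 6-bromo derivative of 26 (C6 epimers) | CC(=O)O[C@H]1C[C@@]2(C)OC(C)(C)O[C@H]2CC/C(C)=C/C(Br)/C1=C(/CO[Si](c3ccccc3)(c3ccccc3)C(C)(C)C)C(=O)OCC
F3 | step 16 | (8R)-allylic alcohol, C8 epimer of 25 | O[C@@H]1C[C@@]2(C)OC(C)(C)O[C@H]2CC/C(C)=C/C/C1=C(/CO[Si](c3ccccc3)(c3ccccc3)C(C)(C)C)C(=O)OCC
A1 | alternative 1 | acyclic epoxy ynal (C6 aldehyde; C7–C11 alkyne) | COc1ccc(COCC#C[C@@H](OC(C)=O)C[C@@](C)(OC(C)=O)[C@H](O[Si](CC)(CC)CC)CC[C@@]2(C)O[C@@H]2C=O)cc1
A2 | alternative 1 | ten-membered epoxy butenolide with C1 silyl ether and C13 PMB ether | CC(=O)O[C@H]1C[C@@](C)(OC(C)=O)[C@H](O[Si](CC)(CC)CC)CC[C@@]2(C)O[C@@H]2[C@H]2OC(=O)C(COCc3ccc(OC)cc3)=C12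
A3 | alternative 2 | cyclodecadienoic acid (5E olefin; C4 hydroxyl; C13 chloroacetate) | CC(=O)O[C@H]1C[C@@](C)(OC(C)=O)C(=O)CC[C@@](C)(O)/C=C/C1=C(/COC(=O)CCl)C(O)=O
A4 | alternative 2 | C13 chloroacetate of the target | CC(=O)O[C@H]1C[C@@](C)(OC(C)=O)C(=O)CC[C@@]2(C)O[C@@H]2[C@H]2OC(=O)C(COC(=O)CCl)=C12
A5 | alternative 3 | acyclic bromo diketone (C9 bromide; C10 methyl ketone) | CC(=O)[C@H](OCc1ccc(OC)cc1)CC[C@@]2(C)O[C@@H]2[C@@H](O[Si](C)(C)C(C)(C)C)C(C(=O)CBr)=C3CO[Si](C(C)(C)C)(C(C)(C)C)OC3
A6 | alternative 3 | ten-membered β-hydroxy ketone | O=C1C[C@@](C)(O)[C@H](OCc2ccc(OC)cc2)CC[C@@]2(C)O[C@@H]2[C@@H](O[Si](C)(C)C(C)(C)C)C1=C3CO[Si](C(C)(C)C)(C(C)(C)C)OC3
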